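## Retrosynthetic overview

1. The 2,5-dihydrofuran is the only ring made in the route and it is made last: OH-directed 5,6-epoxidation of the complete, unprotected C30 polyenal (3S)-3-hydroxy-8'-apo-β-caroten-8'-al, then acid-triggered 5,6-epoxide → 5,8-furanoid shift in the same flask.
2. C30 polyenal ⇐ C27 aldehyde + C3 formyl ylide; C27 aldehyde ⇐ C15 ring phosphonium salt + C12 aldehyde-acetal (C10-dialdehyde + C2 Wittig salt).
3. C15 salt ⇐ Stille union (C6–C7) of a C9 cyclohexenyl triflate with a C6 stannyl dienol made from the commercial enynol.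
4. Triflate ⇐ (4R,6R)-actinol by Mitsunobu inversion (fixes C3) and enol triflation. Ring order: cyclohexene bought with the chiral pool, dihydrofuran closed in the final step.

Assumption 1: carotenoid numbering is used (ring C1–C6, chain C7…C8'); read from the SMILES the target is (3R,5R,8R)-5,8-epoxy-3-hydroxy-5,8-dihydro-8'-apo-β-caroten-8'-al, with 3-OH and the C5–O bond on the same ring face.
Assumption 2: (4R,6R)-actinol, the bulk zeaxanthin intermediate made from ketoisophorone, is taken as a purchasable starting material.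

## Route

Step 1
Reactants: 1 (4R,6R)-4-hydroxy-2,2,6-trimethylcyclohexanone (actinol)
Product: 2 (1S,5R)-3,3,5-trimethyl-4-oxocyclohexyl 4-nitrobenzoate
Conditions: 4-O2NC6H4CO2H, PPh3, DIAD, THF, 0 °C → rt
Reagents that add atoms: 4-nitrobenzoic acid, OC(=O)c1ccc(cc1)[N+](=O)[O-]
Why: Mitsunobu esterification displaces the axial oxyphosphonium by SN2 with clean inversion, so the (4R) carbinol becomes the (4S) ester (the future C3, already in the configuration the target needs) and is protected in the same operation.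

Step 2
Reactants: 2 (1S,5R)-3,3,5-trimethyl-4-oxocyclohexyl 4-nitrobenzoate
Product: 3 (1S)-3,5,5-trimethyl-4-[(trifluoromethanesulfonyl)oxy]cyclohex-3-en-1-yl 4-nitrobenzoate
Conditions: Tf2O (1.5 equiv), 2,6-di-tert-butyl-4-methylpyridine (2 equiv), CH2Cl2, 0 °C → rt, 24 h
Reagents that add atoms: trifluoromethanesulfonic anhydride, O=S(=O)(OS(=O)(=O)C(F)(F)F)C(F)(F)F
Why: The ketone can enolise only towards the methyl-bearing carbon (the other α-carbon is quaternary), so enol triflate formation under non-nucleophilic conditions gives the single tetrasubstituted vinyl triflate, erases the now irrelevant methyl stereocentre and leaves the ester and the carbinol centre untouched.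

Step 3
Reactants: 4 (E)-3-methylpent-2-en-4-yn-1-ol
Product: 5 (2E,4E)-3-methyl-5-(tributylstannyl)penta-2,4-dien-1-ol
Conditions: Bu3SnH (1.1 equiv), PdCl2(PPh3)2 (2 mol%), THF, 0 °C → rt; chromatography
Reagents that add atoms: tributyltin hydride, CCCC[SnH](CCCC)CCCC
Why: Pd-catalysed syn-hydrostannylation of the terminal alkyne of a conjugated E-enyne places tin on the terminal carbon and gives the (E,E)-dienylstannane, the minor internal regioisomer being removed on silica.

Step 4
Reactants: 3 (1S)-3,5,5-trimethyl-4-[(trifluoromethanesulfonyl)oxy]cyclohex-3-en-1-yl 4-nitrobenzoate; 5 (2E,4E)-3-methyl-5-(tributylstannyl)penta-2,4-dien-1-ol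
Product: 6 (1S)-4-[(1E,3E)-5-hydroxy-3-methylpenta-1,3-dien-1-yl]-3,5,5-trimethylcyclohex-3-en-1-yl 4-nitrobenzoate
Conditions: Pd2(dba)3 (2.5 mol%), AsPh3 (20 mol%), NMP, 50 °C
Reagents that add atoms: none
Why: Stille cross-coupling with a weakly donating arsine ligand in a polar solvent is the established way to join hindered 2,6,6-trimethylcyclohexenyl triflates to dienylstannanes, forming C6–C7 with retention of both alkene geometries and tolerating the free alcohol, ester and nitro group.

Step 5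
Reactants: 6 (1S)-4-[(1E,3E)-5-hydroxy-3-methylpenta-1,3-dien-1-yl]-3,5,5-trimethylcyclohex-3-en-1-yl 4-nitrobenzoate
Product: 7 [(2E,4E)-3-methyl-5-{(4S)-2,6,6-trimethyl-4-[(4-nitrobenzoyl)oxy]cyclohex-1-en-1-yl}penta-2,4-dien-1-yl]triphenylphosphonium bromide
Conditions: PPh3·HBr (1.05 equiv), CH2Cl2/MeOH, 0 °C → rt; crystallise (9E salt)
Reagents that add atoms: triphenylphosphine hydrobromide, Br.c1ccc(cc1)P(c1ccccc1)c1ccccc1
Why: Acid ionises the allylic alcohol to a ring-conjugated pentadienyl cation that triphenylphosphine captures at the unhindered terminus (the classical C15 Wittig-salt formation), while the non-allylic ester-bearing centre cannot ionise.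

Step 6
Reactants: 8 (2E,4E,6E)-2,7-dimethylocta-2,4,6-trienedial (C10-dialdehyde, 2.5 equiv); 9 (1,3-dioxolan-2-ylmethyl)triphenylphosphonium bromide
Product: 11 (2E,4E,6E,8E)-9-(1,3-dioxolan-2-yl)-2,7-dimethylnona-2,4,6,8-tetraenal, via dioxolanylmethylidene ylide 10 (not isolated)
Conditions: 9, t-BuOK, THF, 0 °C; add to 8 (2.5 equiv), 0 °C → rt; I2 (cat.), CH2Cl2, rt; recover excess 8
Reagents that add atoms: none
Why: Wittig two-carbon homologation of one formyl group of the symmetrical dialdehyde (used in excess for mono-selectivity) gives a dialdehyde with the two ends differentiated as free CHO and dioxolane, and iodine equilibrates the new alkene to E.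

Step 7
Reactants: 7 [(2E,4E)-3-methyl-5-{(4S)-2,6,6-trimethyl-4-[(4-nitrobenzoyl)oxy]cyclohex-1-en-1-yl}penta-2,4-dien-1-yl]triphenylphosphonium bromide; 11 (2E,4E,6E,8E)-9-(1,3-dioxolan-2-yl)-2,7-dimethylnona-2,4,6,8-tetraenal
Product: 15 (3S)-3-hydroxy-10'-apo-β-caroten-10'-al, via C15 ylide 12 (not isolated), via nitrobenzoate acetal 13 (not isolated), via hydroxy acetal 14 (not isolated)
Conditions: NaOMe (3 equiv), MeOH/CH2Cl2, 0 °C → rt, 3 h; then 1 M HCl, THF, rt, 30 min; then I2 (1 mol%), CH2Cl2, daylight, rt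
Reagents that add atoms: water, O
Why: Wittig olefination by the allylic C15 ylide forms C11=C12, the excess methoxide removes the 4-nitrobenzoate by transesterification, the acidic work-up hydrolyses the dioxolane and iodine-catalysed isomerisation funnels the polyene to all-E, none of which touches the C3 stereocentre.

Step 8
Reactants: 15 (3S)-3-hydroxy-10'-apo-β-caroten-10'-al; 16 2-(triphenylphosphoranylidene)propanal
Product: 17 (3S)-3-hydroxy-8'-apo-β-caroten-8'-al
Conditions: 16 (1.5 equiv), toluene, 80 °C, dark, Ar; then I2 (cat.), rt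
Reagents that add atoms: none
Why: Wittig olefination with the stabilised α-methyl formyl ylide is E-selective and stops after one homologation because the α-methyl enal product is the less electrophilic aldehyde, and the neutral conditions leave the free 3-OH alone.

Step 9
Reactants: 17 (3S)-3-hydroxy-8'-apo-β-caroten-8'-al
Product: 19 (3R,5R,8R)-5,8-epoxy-3-hydroxy-5,8-dihydro-8'-apo-β-caroten-8'-al, via syn-epoxide 18 (not isolated)
Conditions: VO(O-i-Pr)3 (10 mol%), t-BuOOH (1.1 equiv, in decane), BHT (cat.), toluene, −10 °C, dark, Ar; then CSA (10 mol%), −20 → 0 °C; Et3N quench; HPLC separation from the C8 epimer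
Reagents that add atoms: tert-butyl hydroperoxide, CC(C)(C)OO
Why: Proposed new method: the C3 alkoxide binds the vanadium(V) alkylperoxide and delivers oxygen intramolecularly to the syn face of the homoallylic C5=C6 bond only (Sharpless–Michaelson-type hydroxyl-directed epoxidation, setting 5R from C3), after which acid ionises the allylic C6–O bond to a polyenyl cation that the C5 oxygen recloses at C8 with C5 retained (the biogenetic epoxide–furanoid rearrangement), C8 arising without intrinsic control so that the 8R epimer is taken by chromatography; the closest known reactions are peracid 5,6-epoxidation of intact carotenoids and their acid-catalysed furanoid rearrangement.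

## Compound list

1 | (4R,6R)-4-hydroxy-2,2,6-trimethylcyclohexanone (actinol) | C[C@@H]1C[C@@H](O)CC(C)(C)C1=O | starting material
2 | (1S,5R)-3,3,5-trimethyl-4-oxocyclohexyl 4-nitrobenzoate | C[C@@H]1C[C@H](OC(=O)c2ccc(cc2)[N+](=O)[O-])CC(C)(C)C1=O | intermediate
3 | (1S)-3,5,5-trimethyl-4-[(trifluoromethanesulfonyl)oxy]cyclohex-3-en-1-yl 4-nitrobenzoate | CC1=C(OS(=O)(=O)C(F)(F)F)C(C)(C)C[C@@H](OC(=O)c2ccc(cc2)[N+](=O)[O-])C1 | intermediate
4 | (E)-3-methylpent-2-en-4-yn-1-ol | C#C/C(C)=C/CO | starting material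
5 | (2E,4E)-3-methyl-5-(tributylstannyl)penta-2,4-dien-1-ol | CCCC[Sn](CCCC)(CCCC)/C=C/C(C)=C/CO | intermediate
6 | (1S)-4-[(1E,3E)-5-hydroxy-3-methylpenta-1,3-dien-1-yl]-3,5,5-trimethylcyclohex-3-en-1-yl 4-nitrobenzoate | OC/C=C(C)/C=C/C1=C(C)C[C@H](OC(=O)c2ccc(cc2)[N+](=O)[O-])CC1(C)C | intermediate
7 | [(2E,4E)-3-methyl-5-{(4S)-2,6,6-trimethyl-4-[(4-nitrobenzoyl)oxy]cyclohex-1-en-1-yl}penta-2,4-dien-1-yl]triphenylphosphonium bromide | [Br-].c1ccccc1[P+](c1ccccc1)(c1ccccc1)C/C=C(C)/C=C/C1=C(C)C[C@H](OC(=O)c2ccc(cc2)[N+](=O)[O-])CC1(C)C | intermediate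
8 | (2E,4E,6E)-2,7-dimethylocta-2,4,6-trienedial | O=C/C(C)=C/C=C/C=C(C)/C=O | starting material
9 | (1,3-dioxolan-2-ylmethyl)triphenylphosphonium bromide | [Br-].C1COC(O1)C[P+](c1ccccc1)(c1ccccc1)c1ccccc1 | starting material
10 | (1,3-dioxolan-2-ylmethylidene)triphenylphosphorane (ylide of 9, not isolated) | C1COC(O1)[CH-][P+](c1ccccc1)(c1ccccc1)c1ccccc1 | intermediate
11 | (2E,4E,6E,8E)-9-(1,3-dioxolan-2-yl)-2,7-dimethylnona-2,4,6,8-tetraenal | O=C/C(C)=C/C=C/C=C(C)/C=C/C1OCCO1 | intermediate
12 | ylide of 7 (C11 carbanion, ester still in place, not isolated) | c1ccccc1[P+](c1ccccc1)(c1ccccc1)[CH-]/C=C(C)/C=C/C1=C(C)C[C@H](OC(=O)c2ccc(cc2)[N+](=O)[O-])CC1(C)C | intermediate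
13 | (3S)-3-(4-nitrobenzoyloxy)-10'-apo-β-caroten-10'-al ethylene acetal (drawn all-E, not isolated) | C1COC(O1)/C=C/C(C)=C/C=C/C=C(C)/C=C/C=C(C)/C=C/C1=C(C)C[C@H](OC(=O)c2ccc(cc2)[N+](=O)[O-])CC1(C)C | intermediate
14 | (3S)-3-hydroxy-10'-apo-β-caroten-10'-al ethylene acetal (not isolated) | C1COC(O1)/C=C/C(C)=C/C=C/C=C(C)/C=C/C=C(C)/C=C/C1=C(C)C[C@H](O)CC1(C)C | intermediate
15 | (3S)-3-hydroxy-10'-apo-β-caroten-10'-al | O=C/C=C/C(C)=C/C=C/C=C(C)/C=C/C=C(C)/C=C/C1=C(C)C[C@H](O)CC1(C)C | intermediate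
16 | 2-(triphenylphosphoranylidene)propanal | CC(C=O)=P(c1ccccc1)(c1ccccc1)c1ccccc1 | starting material
17 | (3S)-3-hydroxy-8'-apo-β-caroten-8'-al | O=C/C(C)=C/C=C/C(C)=C/C=C/C=C(C)/C=C/C=C(C)/C=C/C1=C(C)C[C@H](O)CC1(C)C | intermediate
18 | (3R,5R,6S)-5,6-epoxy-3-hydroxy-5,6-dihydro-8'-apo-β-caroten-8'-al (syn-epoxide, not isolated) | O=C/C(C)=C/C=C/C(C)=C/C=C/C=C(C)/C=C/C=C(C)/C=C/[C@@]12O[C@]1(C)C[C@H](O)CC2(C)C | intermediate
19 | (3R,5R,8R)-5,8-epoxy-3-hydroxy-5,8-dihydro-8'-apo-β-caroten-8'-al (CNP0118413.1) | C\C(C=O)=C/C=C/C(C)=C/C=C/C=C(C)/C=C/C=C(\C)[C@H]1C=C2C(C)(C)C[C@@H](O)C[C@@]2(C)O1 | target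

## Totals and risks

Total step count: 9. Longest linear sequence: 7 (steps 1, 2, 4, 5, 7, 8, 9 from actinol 1).

Most likely to fail, first: step 9. The peroxide may bleach the polyenal by radical or non-directed oxidation. The ring closure gives both C8 epimers, roughly 1:1 expected, so at most about half of the material is 19 per pass. A minor 3,6-oxide from attack of the 3-OH at C6 is also possible. The fallback moves ring formation one C–C bond earlier, so the oxidant never meets the longest chromophore and the epimer problem is handled on a smaller aldehyde. It sets out from 15, which is treated with the same vanadium/t-BuOOH system to give (3R,5R,6S)-5,6-epoxy-3-hydroxy-5,6-dihydro-10'-apo-β-caroten-10'-al F1, not isolated. Camphorsulfonic acid then rearranges it to (3R,5R,8R)-5,8-epoxy-3-hydroxy-5,8-dihydro-10'-apo-β-caroten-10'-al F2 together with its 8S epimer F3. F2 and F3 are separated on silica, and F3 is returned to catalytic acid, where reversible C8–O ionisation re-equilibrates it to more F2. F2 is then homologated with ylide 16 in toluene at 60 °C, neutral conditions that do not open the furanoid, and the route is rejoined at 19.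

Second: step 4. Transmetalation onto the tetrasubstituted, doubly flanked cyclohexenyl palladium may be too slow, leading to triflate hydrolysis or stannane homocoupling. The fallback reverses the polarity of the union. It sets out from 3 and 5. Miyaura borylation of 3 (B2pin2, PdCl2(dppf), KOAc, dioxane, 80 °C) gives (1S)-3,5,5-trimethyl-4-(4,4,5,5-tetramethyl-1,3,2-dioxaborolan-2-yl)cyclohex-3-en-1-yl 4-nitrobenzoate F4. Iododestannylation of 5 (I2, CH2Cl2, 0 °C) gives (2E,4E)-5-iodo-3-methylpenta-2,4-dien-1-ol F5. Suzuki–Miyaura coupling of F4 with F5 (Pd(PPh3)4, K3PO4, THF/H2O, rt) then puts the unhindered partner through oxidative addition and rejoins the route at 6.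

Third: step 7. Three events share one flask (olefination, ester methanolysis, acetal hydrolysis) and the E/Z mixture must be equilibrated; incomplete methanolysis or aldol side reactions of 11 under methoxide would cost material. The fallback changes the order of fragment union and separates the events. It sets out from 7 and 8. The ylide 12 from 7 (NaOMe, MeOH/CH2Cl2) is added to excess 8 (3 equiv) to give (3S)-3-(4-nitrobenzoyloxy)-12'-apo-β-caroten-12'-al F6, which is methanolysed in the same pot to (3S)-3-hydroxy-12'-apo-β-caroten-12'-al F7; F7 is purified. F7 then takes the ylide 10 generated from 9 (2.2 equiv, because of the free hydroxyl) to give acetal 14, where the route is rejoined, and the acid work-up of step 7 delivers 15.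

## Further compounds

F1 | step 9 | (3R,5R,6S)-5,6-epoxy-3-hydroxy-5,6-dihydro-10'-apo-β-caroten-10'-al | O=C/C=C/C(C)=C/C=C/C=C(C)/C=C/C=C(C)/C=C/[C@@]12O[C@]1(C)C[C@H](O)CC2(C)C
F2 | step 9 | (3R,5R,8R)-5,8-epoxy-3-hydroxy-5,8-dihydro-10'-apo-β-caroten-10'-al | O=C/C=C/C(C)=C/C=C/C=C(C)/C=C/C=C(\C)[C@H]1C=C2C(C)(C)C[C@@H](O)C[C@@]2(C)O1
F3 | step 9 | (3R,5R,8S)-5,8-epoxy-3-hydroxy-5,8-dihydro-10'-apo-β-caroten-10'-al | O=C/C=C/C(C)=C/C=C/C=C(C)/C=C/C=C(\C)[C@@H]1C=C2C(C)(C)C[C@@H](O)C[C@@]2(C)O1
F4 | step 4 | (1S)-3,5,5-trimethyl-4-(4,4,5,5-tetramethyl-1,3,2-dioxaborolan-2-yl)cyclohex-3-en-1-yl 4-nitrobenzoate | CC1=C(B2OC(C)(C)C(C)(C)O2)C(C)(C)C[C@@H](OC(=O)c2ccc(cc2)[N+](=O)[O-])C1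
F5 | step 4 | (2E,4E)-5-iodo-3-methylpenta-2,4-dien-1-ol | I/C=C/C(C)=C/CO
F6 | step 7 | (3S)-3-(4-nitrobenzoyloxy)-12'-apo-β-caroten-12'-al | O=C/C(C)=C/C=C/C=C(C)/C=C/C=C(C)/C=C/C1=C(C)C[C@H](OC(=O)c2ccc(cc2)[N+](=O)[O-])CC1(C)C
F7 | step 7 | (3S)-3-hydroxy-12'-apo-β-caroten-12'-al | O=C/C(C)=C/C=C/C=C(C)/C=C/C=C(C)/C=C/C1=C(C)C[C@H](O)CC1(C)C
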